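Readings and results come from a simulation for an exercise; the scatter is artificial.

A small charge, c(starting material) = 0.10 M beside c(protic impurity) = 0.0200 M, stands for 3.0 h, and I want to know who holds the largest share then.

| flask | starting material | protic impurity | remark | time |
|---|---|---|---|---|
| green | 0.067 M | 0.020 M | run made earlier |  |
| grey | 0.15 M | 0.020 M | run made earlier |  |
| flask | 0.10 M | 0.0200 M |  | 3.0 h |

| run | time / min | intermediate B / % | intermediate A / % | target / % | intermediate D / % | intermediate C / % | starting material / % | intermediate E / % |
|---|---|---|---|---|---|---|---|---|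
| green | 6.00 | 7 | 7 | 0 | 1 | 1 | 79 | 0 |
| green | 15.0 | 10 | 16 | 0 | 0 | 5 | 53 | 2 |
| green | 30.0 | 13 | 23 | 7 | 1 | 3 | 33 | 0 |
| green | 50.0 | 15 | 23 | 11 | 1 | 7 | 19 | 3 |
| green | 60.0 | 13 | 22 | 14 | 1 | 5 | 14 | 1 |
| green | 80.0 | 12 | 22 | 22 | 0 | 10 | 9 | 1 |
| green | 120 | 8 | 14 | 33 | 2 | 12 | 3 | 2 |
| grey | 15.0 | 9 | 18 | 0 | 0 | 1 | 57 | 1 |
| grey | 30.0 | 19 | 23 | 7 | 2 | 4 | 36 | 0 |
| grey | 50.0 | 17 | 26 | 12 | 2 | 7 | 20 | 1 |
| grey | 60.0 | 18 | 23 | 18 | 1 | 8 | 17 | 0 |
| grey | 80.0 | 14 | 23 | 22 | 4 | 10 | 10 | 2 |
| grey | 90.0 | 13 | 22 | 28 | 0 | 11 | 6 | 0 |
| grey | 120 | 7 | 21 | 33 | 5 | 9 | 7 | 3 |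

(each reading ± 1.5 percentage points)

- percentages count the starting material that a species holds: one idle adduct or side product counts as two
- target is meant together with its idle adduct
- the analysis behind the earlier runs scatters by 1.5 percentage points, standard deviation
- steps that have been proposed: starting material -> intermediate A; starting material <-> intermediate B; intermediate B <-> intermediate C; intermediate A -> target; intermediate C <-> intermediate D; intermediate D <-> intermediate E; starting material + target <-> idle adduct; starting material + protic impurity -> quenched substrate; starting material + intermediate D -> side product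
- in an amount of target, one idle adduct counts as one target
- a reading or a percentage of starting material is of its free form alone

1. the largest share of what was charged as starting material, at 3.0 h belongs to (intermediate A / intermediate B / intermediate C / target / intermediate D / intermediate E)
2. the largest share itself, whichever of these holds it, in percent of the starting material charged

Intermediate A has one proposed exit, to target, so I count its half-lives. I take the half-life of intermediate A from the target gained per intermediate A standing, green and grey pooled from 60.0 min to 120 min, and read 48.9 min. Green's starting material reads a half-life of 21.6 min, which counts its loss by the proposed exits together, not by the step to intermediate A.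

My bench rule is that each half-life hands half of what intermediate A holds to target. It stops working while starting material still feeds intermediate A, so, as a rough border, I want the ratio of the two half-lives times starting material over intermediate A to stand below one. Green reads 3.25 at 30.0 min and 0.925 at 80.0 min; grey reads 0.754 at 120 min.

So I start at 120 min, from the green and grey means: target 33.0%, intermediate A 17.5%. The remaining time is 1.23 half-lives, which gives target 43.0% and intermediate A 7.48%. That target stands above intermediate A and green's intermediate C reading of 12%.

The forecast says target at 46%, range 40% to 52%, higher than mine, because it adds “plus 2–3 from returning B and leftover starting material”.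

The flask gives target at 42.3%, inside the forecast's range.

    starting material → intermediate A (k = 2.70 × 10⁻⁴ s⁻¹)
    starting material ⇌ intermediate B (K = 1.60, k = 2.10 × 10⁻⁴ s⁻¹)
    intermediate B ⇌ intermediate C (K = 5.60, k = 2.00 × 10⁻⁴ s⁻¹)
    intermediate A → target (k = 2.20 × 10⁻⁴ s⁻¹)
    intermediate C ⇌ intermediate D (K = 2.90, k = 1.30 × 10⁻⁴ s⁻¹)
    intermediate D ⇌ intermediate E (K = 2.10, k = 7.40 × 10⁻⁴ s⁻¹)
    starting material + target ⇌ idle adduct, settled at all times (K = 9.90 L mol⁻¹)
    starting material + protic impurity → quenched substrate (k = 0.0150 L mol⁻¹ s⁻¹)
    starting material + intermediate D → side product (k = 0.00140 L mol⁻¹ s⁻¹)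

In this flask, intermediate A is made 2.22 times faster than it is used at 0.428 h, but at 3.00 h its making is only 0.306 of its use, each step taken net. It ends at 9.86%, above my 7.48%, with that feed still running against the 48.9 min count. Read at 8.0 h, the same flask gets 6.13 more half-lives, so nearly all of that intermediate A should turn over, giving target about 52.2%. The computed neighbour holds 55.6%, with intermediate A at 0.695%.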